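## Retrosynthetic overview

1. Target 38 is opened at the O1–C2 bond of dihydrobenzofuran unit 1 (benzo ring B). C2 is benzylic to guaiacyl ring A, whose hydroxyl lies para to it, so the C7a oxygen of ring B can add to a ring A para-quinone methide. The precursor 35 is the ring-opened 1,3-diacetate with unit 2 intact and the two phenols and two alcohols as TBS ethers, so that fluoride in THF frees both phenols together in a non-nucleophilic medium.
2. 35 comes from an Evans syn aldol (C2–C3 bond) of the ring B arylacetyl imide 31 with O-TBS-vanillin 17, then LiBH4 and acetylation. (R)-4-Benzyl-2-oxazolidinone fixes C3; the carbinol centre is erased later.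
3. 31 comes from the unit 2 phenol 24 by silylation, oxidative cleavage of the ring B allyl group to CH2CO2H, Suzuki coupling of the ring C bromide with boronate 28, and N-acylation of the auxiliary.
4. 24 comes from the same quinone methide closure (O1'–C2') after an Evans aldol of ring C imide 11 with silylated 5-allylvanillin 16. Both 11 and 16 arise by O-allylation and Claisen rearrangement, from 4-bromo-2-methoxyphenol and vanillin.
5. Ring order: dihydrofuran ring of unit 2 (step 13), then dihydrofuran ring of unit 1 (step 21, the last step).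

Key step: step 21

Remark: TBS = tert-butyldimethylsilyl, Piv = pivaloyl, dppf = 1,1'-bis(diphenylphosphino)ferrocene; boronate 28 is taken as a catalogue reagent; the carbinol centres made in steps 10 and 18 are written as the syn-aldol isomers, but both are erased when the quinone methides form, so only the aryl-bearing centres have to be set.

## Route

Step 1
Reactants: 1 4-bromo-2-methoxyphenol; 2 allyl bromide
Product: 3 1-(allyloxy)-4-bromo-2-methoxybenzene
Conditions: K2CO3, acetone, reflux
Reagents that add atoms: none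
Why: Williamson ether synthesis, in which the phenoxide is alkylated on oxygen by the unhindered allylic bromide and nothing else in 1 can react.

Step 2
Reactants: 3 1-(allyloxy)-4-bromo-2-methoxybenzene
Product: 5 2-allyl-4-bromo-6-methoxyphenol, via ortho-dienone 4 (not isolated)
Conditions: N,N-diethylaniline, 200 °C
Reagents that add atoms: none
Why: Aromatic Claisen rearrangement, whose [3,3] shift can only go to C6 because the other ortho position carries the methoxy group and the para position the bromine, after which dienone 4 rearomatises by tautomerisation.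

Step 3
Reactants: 5 2-allyl-4-bromo-6-methoxyphenol
Product: 6 (2-allyl-4-bromo-6-methoxyphenoxy)(tert-butyl)dimethylsilane
Conditions: TBSCl, imidazole, DMF, rt
Reagents that add atoms: tert-butyldimethylsilyl chloride (TBSCl), CC(C)(C)[Si](C)(C)Cl
Why: Imidazole-promoted O-silylation of the phenol, giving an ether that should survive every step up to the fluoride treatment of step 13.

Step 4
Reactants: 6 (2-allyl-4-bromo-6-methoxyphenoxy)(tert-butyl)dimethylsilane
Product: 8 [5-bromo-2-(tert-butyldimethylsilyloxy)-3-methoxyphenyl]acetic acid, via arylacetaldehyde 7 (not isolated)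
Conditions: O3, MeCN/H2O (9:1), 0 °C; then NaClO2, NaH2PO4, 0 °C to rt
Reagents that add atoms: ozone, O=[O+][O-]; water, O; sodium chlorite, [Na+].[O-]Cl=O
Why: Ozonolysis of the terminal alkene in wet acetonitrile (water intercepts the carbonyl oxide, so aldehyde 7 forms without a reductant) followed in the same flask by Pinnick oxidation, with the hydrogen peroxide released in the first stage scavenging hypochlorite and the bromo-substituted arene reacting with ozone far more slowly than the alkene.

Step 5
Reactants: 8 [5-bromo-2-(tert-butyldimethylsilyloxy)-3-methoxyphenyl]acetic acid; 9 (R)-4-benzyl-2-oxazolidinone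
Product: 11 (R)-4-benzyl-3-{[5-bromo-2-(tert-butyldimethylsilyloxy)-3-methoxyphenyl]acetyl}oxazolidin-2-one, via mixed pivalic anhydride 10 (not isolated)
Conditions: PivCl, Et3N, THF, −20 °C; then 9, LiCl, rt
Reagents that add atoms: none
Why: N-acylation of the oxazolidinone through the mixed pivalic anhydride, in which LiCl/Et3N activates the N–H and the attack goes to the unhindered arylacetyl carbonyl.

Step 6
Reactants: 12 vanillin; 2 allyl bromide
Product: 13 4-(allyloxy)-3-methoxybenzaldehyde
Conditions: K2CO3, acetone, reflux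
Reagents that add atoms: none
Why: Williamson ether synthesis on the phenoxide of vanillin, the aldehyde being inert to carbonate.

Step 7
Reactants: 13 4-(allyloxy)-3-methoxybenzaldehyde
Product: 15 3-allyl-4-hydroxy-5-methoxybenzaldehyde, via ortho-dienone 14 (not isolated)
Conditions: neat, N2, 200 °C
Reagents that add atoms: none
Why: Aromatic Claisen rearrangement to the only free ortho position (C5), followed by tautomerisation of dienone 14 to the phenol.

Step 8
Reactants: 15 3-allyl-4-hydroxy-5-methoxybenzaldehyde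
Product: 16 3-allyl-4-(tert-butyldimethylsilyloxy)-5-methoxybenzaldehyde
Conditions: TBSCl, imidazole, DMF, rt
Reagents that add atoms: tert-butyldimethylsilyl chloride (TBSCl), CC(C)(C)[Si](C)(C)Cl
Why: O-silylation of the phenol, so that the aldehyde can serve as acceptor for a boron enolate and the ring B oxygen can later be freed by fluoride.

Step 9
Reactants: 12 vanillin
Product: 17 4-(tert-butyldimethylsilyloxy)-3-methoxybenzaldehyde
Conditions: TBSCl, imidazole, CH2Cl2, rt
Reagents that add atoms: tert-butyldimethylsilyl chloride (TBSCl), CC(C)(C)[Si](C)(C)Cl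
Why: O-silylation of the phenol, which gives the ring A aldehyde in the form needed for the aldol of step 18 and for the fluoride trigger of step 21.

Step 10
Reactants: 11 ring C arylacetyl imide; 16 3-allyl-4-(tert-butyldimethylsilyloxy)-5-methoxybenzaldehyde
Product: 19 (2R,3R) syn-aldol adduct of 11 and 16, via boron enolate 18 (not isolated)
Conditions: Bu2BOTf, iPr2NEt, CH2Cl2, 0 °C; then 16, −78 to 0 °C; then pH 7 phosphate buffer, MeOH, H2O2, 0 °C
Reagents that add atoms: none
Why: Evans syn aldol reaction, in which the (Z)-boron enolate 18 reacts through a closed chair transition state on the enolate face away from the benzyl group of the auxiliary, setting the aryl-bearing carbon as R (the future C3' of unit 2, S once the imide is reduced) and the carbinol centre syn to it.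

Step 11
Reactants: 19 (2R,3R) syn-aldol adduct
Product: 20 (1R,2S)-1-(3-allyl-4-TBSO-5-methoxyphenyl)-2-(5-bromo-2-TBSO-3-methoxyphenyl)propane-1,3-diol
Conditions: LiBH4, MeOH (1.1 equiv), THF, 0 °C
Reagents that add atoms: none
Why: Reductive cleavage of the N-acyloxazolidinone, in which borohydride reduces the exocyclic imide carbonyl to CH2OH and releases auxiliary 9 at a temperature at which the aryl-bearing stereocentre, the silyl ethers, the allyl group and the aryl bromide should persist.

Step 12
Reactants: 20 (1R,2S)-1,3-diol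
Product: 21 (1R,2S)-1,3-diacetate of 20
Conditions: Ac2O, pyridine, DMAP (cat.), CH2Cl2, 0 °C to rt
Reagents that add atoms: acetic anhydride, CC(=O)OC(C)=O
Why: DMAP-catalysed acetylation of the primary and the secondary benzylic alcohol, the benzylic acetate being the leaving group for the quinone methide of step 13.

Step 13
Reactants: 21 (1R,2S)-1,3-diacetate
Product: 24 2-allyl-4-[(2R,3S)-5-bromo-3-(hydroxymethyl)-7-methoxy-2,3-dihydrobenzofuran-2-yl]-6-methoxyphenol, via quinone methide 22 (not isolated), via cyclised acetate 23 (not isolated)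
Conditions: TBAF, THF, 0 °C; then K2CO3, MeOH, rt
Reagents that add atoms: none
Why: Fluoride-triggered para-quinone methide formation with intramolecular oxa-Michael capture, in which desilylation of both aryl ethers lets the ring B phenoxide expel the para-benzylic acetate, the ring C phenoxide closes the ring 5-exo-trig on the methide carbon anti to the C3' acetoxymethyl group to give the trans (2R,3S) dihydrobenzofuran whatever the carbinol configuration was, and carbonate in methanol then transesterifies the primary acetate.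

Step 14
Reactants: 24 unit 2 phenol
Product: 25 bis-TBS ether of 24 (ring B aryl O-TBS and C3' CH2O-TBS)
Conditions: TBSCl, imidazole, DMF, rt to 40 °C
Reagents that add atoms: tert-butyldimethylsilyl chloride (TBSCl), CC(C)(C)[Si](C)(C)Cl
Why: O-silylation of the ring B phenol and of the primary alcohol, which keeps the ring B oxygen from lactonising onto the acid made next and locks unit 2 against re-opening.

Step 15
Reactants: 25 bis-TBS ether of 24
Product: 27 ring B arylacetic acid (ring C still brominated), via arylacetaldehyde 26 (not isolated)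
Conditions: O3, MeCN/H2O (9:1), 0 °C; then NaClO2, NaH2PO4, 0 °C to rt
Reagents that add atoms: ozone, O=[O+][O-]; water, O; sodium chlorite, [Na+].[O-]Cl=O
Why: The same ozonolysis and Pinnick oxidation as in step 4, selective for the terminal alkene because the arenes react far more slowly with ozone and the silyl ethers, the aryl bromide and the benzylic ether are inert to buffered chlorite.

Step 16
Reactants: 27 ring B arylacetic acid (bromide); 28 (E)-2-[3-(tert-butyldimethylsilyloxy)prop-1-en-1-yl]-4,4,5,5-tetramethyl-1,3,2-dioxaborolane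
Product: 29 ring B arylacetic acid bearing the (E)-3-(TBSO)prop-1-enyl chain on ring C
Conditions: Pd(dppf)Cl2 (5 mol %), K3PO4, THF/H2O (10:1), 60 °C
Reagents that add atoms: none
Why: Suzuki–Miyaura coupling, in which zerovalent palladium inserts into the only C–Br bond and the alkenyl boronate transmetallates with retention so that the E alkene is carried over, while the carboxylate and the hindered silyl ethers should tolerate the mild phosphate base.

Step 17
Reactants: 29 ring B arylacetic acid; 9 (R)-4-benzyl-2-oxazolidinone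
Product: 31 ring B arylacetyl imide (unit 2 intact), via mixed pivalic anhydride 30 (not isolated)
Conditions: PivCl, Et3N, THF, −20 °C; then 9, LiCl, rt
Reagents that add atoms: none
Why: N-acylation of the oxazolidinone through the mixed pivalic anhydride as in step 5, under conditions mild enough for the silyl ethers and the allylic silyl ether.

Step 18
Reactants: 31 ring B arylacetyl imide; 17 4-(tert-butyldimethylsilyloxy)-3-methoxybenzaldehyde
Product: 33 (2R,3R) syn-aldol adduct of 31 and 17, via boron enolate 32 (not isolated)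
Conditions: Bu2BOTf, iPr2NEt, CH2Cl2, 0 °C; then 17, −78 to 0 °C; then pH 7 phosphate buffer, MeOH, H2O2, 0 °C
Reagents that add atoms: none
Why: Evans syn aldol reaction as in step 10, in which the auxiliary alone (the stereocentres of unit 2 are remote) directs the aldehyde to the enolate face that makes the ring B-bearing carbon R (C3 of unit 1, S once the imide is reduced), the carbinol centre again being inconsequential.

Step 19
Reactants: 33 (2R,3R) syn-aldol adduct
Product: 34 (1R,2S)-1,3-diol (ring-opened unit 1, four TBS ethers)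
Conditions: LiBH4, MeOH (1.1 equiv), THF, 0 °C
Reagents that add atoms: none
Why: Reductive cleavage of the N-acyloxazolidinone to the primary alcohol with release of auxiliary 9, leaving the silyl ethers, the alkene and both dihydrobenzofuran stereocentres untouched.

Step 20
Reactants: 34 (1R,2S)-1,3-diol
Product: 35 (1R,2S)-1,3-diacetate (precursor of the key step)
Conditions: Ac2O, pyridine, DMAP (cat.), CH2Cl2, 0 °C to rt
Reagents that add atoms: acetic anhydride, CC(=O)OC(C)=O
Why: DMAP-catalysed acetylation of the two free hydroxyls, which installs the benzylic leaving group para to the silylated ring A oxygen.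

Step 21
Reactants: 35 (1R,2S)-1,3-diacetate
Product: 38 target CNP0250921.1, via quinone methide 36 (not isolated), via target monoacetate 37 (not isolated)
Conditions: TBAF, THF, 0 °C to rt; then K2CO3, MeOH, rt
Reagents that add atoms: none
Why: Fluoride removes the two aryl silyl ethers within minutes, the ring A phenoxide expels the para-benzylic acetate by 1,6-elimination to give the planar quinone methide 36 (so the carbinol configuration of 35 is irrelevant), and the ring B phenoxide adds to the exocyclic methide carbon, forming O1–C2 and rearomatising ring A. The closest known reaction type is the fluoride- or base-triggered generation of para-quinone methides from O-protected 4-hydroxybenzyl esters with intramolecular capture by a phenol, the ring-closing half of the biosynthetic 8–5' coupling and a standard entry to trans-phenylcoumarans in lignin model chemistry. The dihydrofuran ring of unit 1 closes in the 5-exo-trig mode. The new stereocentre C2 is controlled by the fixed C3 centre: the phenoxide attacks the methide face anti to the C3 acetoxymethyl group, and since the addition is reversible under basic conditions the thermodynamically preferred trans (2R,3S) ring should result. The step needs capture of the methide by the ring B oxygen and not by an external nucleophile or by loss of the C3 proton, which is secured by unveiling both phenols together in non-nucleophilic THF and by the intramolecular five-membered attack. Fluoride then strips the two alkyl silyl ethers and carbonate in methanol transesterifies the primary acetate of 37, conditions that leave the acid-labile cinnamyl alcohol untouched.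

## Compound list

Ar* in the names below = 2-(TBSO)-3-methoxy-5-{(2R,3S)-3-(TBSO-methyl)-5-[(E)-3-(TBSO)prop-1-enyl]-7-methoxy-2,3-dihydrobenzofuran-2-yl}phenyl.

1 | 4-bromo-2-methoxyphenol | COc1cc(Br)ccc1O | starting material
2 | allyl bromide | C=CCBr | starting material
3 | 1-(allyloxy)-4-bromo-2-methoxybenzene | COc1cc(Br)ccc1OCC=C | intermediate
4 | 6-allyl-4-bromo-2-methoxycyclohexa-2,4-dien-1-one (ortho-dienone, not isolated) | COC1=CC(Br)=CC(CC=C)C1=O | intermediate
5 | 2-allyl-4-bromo-6-methoxyphenol | COc1cc(Br)cc(CC=C)c1O | intermediate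
6 | (2-allyl-4-bromo-6-methoxyphenoxy)(tert-butyl)dimethylsilane | COc1cc(Br)cc(CC=C)c1O[Si](C)(C)C(C)(C)C | intermediate
7 | [5-bromo-2-(tert-butyldimethylsilyloxy)-3-methoxyphenyl]acetaldehyde (not isolated) | COc1cc(Br)cc(CC=O)c1O[Si](C)(C)C(C)(C)C | intermediate
8 | [5-bromo-2-(tert-butyldimethylsilyloxy)-3-methoxyphenyl]acetic acid | COc1cc(Br)cc(CC(=O)O)c1O[Si](C)(C)C(C)(C)C | intermediate
9 | (R)-4-benzyl-2-oxazolidinone | O=C1N[C@H](Cc2ccccc2)CO1 | starting material
10 | mixed anhydride of 8 with pivalic acid (not isolated) | COc1cc(Br)cc(CC(=O)OC(=O)C(C)(C)C)c1O[Si](C)(C)C(C)(C)C | intermediate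
11 | (R)-4-benzyl-3-{[5-bromo-2-(tert-butyldimethylsilyloxy)-3-methoxyphenyl]acetyl}oxazolidin-2-one (ring C imide) | COc1cc(Br)cc(CC(=O)N2C(=O)OC[C@H]2Cc2ccccc2)c1O[Si](C)(C)C(C)(C)C | intermediate
12 | vanillin | COc1cc(C=O)ccc1O | starting material
13 | 4-(allyloxy)-3-methoxybenzaldehyde | COc1cc(C=O)ccc1OCC=C | intermediate
14 | 3-allyl-5-methoxy-4-oxocyclohexa-1,5-diene-1-carbaldehyde (ortho-dienone, not isolated) | COC1=CC(C=O)=CC(CC=C)C1=O | intermediate
15 | 3-allyl-4-hydroxy-5-methoxybenzaldehyde (5-allylvanillin) | COc1cc(C=O)cc(CC=C)c1O | intermediate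
16 | 3-allyl-4-(tert-butyldimethylsilyloxy)-5-methoxybenzaldehyde (ring B aldehyde) | COc1cc(C=O)cc(CC=C)c1O[Si](C)(C)C(C)(C)C | intermediate
17 | 4-(tert-butyldimethylsilyloxy)-3-methoxybenzaldehyde (ring A aldehyde) | COc1cc(C=O)ccc1O[Si](C)(C)C(C)(C)C | intermediate
18 | (Z)-O-dibutylboryl enolate of 11 (not isolated) | CCCCB(CCCC)O/C(=C\c1cc(Br)cc(OC)c1O[Si](C)(C)C(C)(C)C)N1C(=O)OC[C@H]1Cc1ccccc1 | intermediate
19 | (R)-4-benzyl-3-[(2R,3R)-3-(3-allyl-4-TBSO-5-methoxyphenyl)-2-(5-bromo-2-TBSO-3-methoxyphenyl)-3-hydroxypropanoyl]oxazolidin-2-one | O=C([C@H](c1cc(Br)cc(OC)c1O[Si](C)(C)C(C)(C)C)[C@@H](O)c1cc(OC)c(O[Si](C)(C)C(C)(C)C)c(CC=C)c1)N1C(=O)OC[C@H]1Cc1ccccc1 | intermediate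
20 | (1R,2S)-1-(3-allyl-4-TBSO-5-methoxyphenyl)-2-(5-bromo-2-TBSO-3-methoxyphenyl)propane-1,3-diol | OC[C@H](c1cc(Br)cc(OC)c1O[Si](C)(C)C(C)(C)C)[C@@H](O)c1cc(OC)c(O[Si](C)(C)C(C)(C)C)c(CC=C)c1 | intermediate
21 | (1R,2S)-1-(3-allyl-4-TBSO-5-methoxyphenyl)-2-(5-bromo-2-TBSO-3-methoxyphenyl)propane-1,3-diyl diacetate | CC(=O)OC[C@H](c1cc(Br)cc(OC)c1O[Si](C)(C)C(C)(C)C)[C@@H](OC(C)=O)c1cc(OC)c(O[Si](C)(C)C(C)(C)C)c(CC=C)c1 | intermediate
22 | ring B para-quinone methide: 3-(3-allyl-5-methoxy-4-oxocyclohexa-2,5-dien-1-ylidene)-2-(5-bromo-2-hydroxy-3-methoxyphenyl)propyl acetate, stereocentre as in 21 (not isolated) | CC(=O)OC[C@H](c1cc(Br)cc(OC)c1O)C=C1C=C(OC)C(=O)C(CC=C)=C1 | intermediate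
23 | [(2R,3S)-2-(3-allyl-4-hydroxy-5-methoxyphenyl)-5-bromo-7-methoxy-2,3-dihydrobenzofuran-3-yl]methyl acetate (not isolated) | COc1cc([C@@H]2Oc3c(OC)cc(Br)cc3[C@H]2COC(C)=O)cc(CC=C)c1O | intermediate
24 | 2-allyl-4-[(2R,3S)-5-bromo-3-(hydroxymethyl)-7-methoxy-2,3-dihydrobenzofuran-2-yl]-6-methoxyphenol (unit 2 phenol) | COc1cc([C@@H]2Oc3c(OC)cc(Br)cc3[C@H]2CO)cc(CC=C)c1O | intermediate
25 | bis-TBS ether of 24: (2R,3S)-2-(3-allyl-4-TBSO-5-methoxyphenyl)-5-bromo-3-(TBSO-methyl)-7-methoxy-2,3-dihydrobenzofuran | COc1cc([C@@H]2Oc3c(OC)cc(Br)cc3[C@H]2CO[Si](C)(C)C(C)(C)C)cc(CC=C)c1O[Si](C)(C)C(C)(C)C | intermediate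
26 | {2-TBSO-5-[(2R,3S)-5-bromo-3-(TBSO-methyl)-7-methoxy-2,3-dihydrobenzofuran-2-yl]-3-methoxyphenyl}acetaldehyde (not isolated) | COc1cc([C@@H]2Oc3c(OC)cc(Br)cc3[C@H]2CO[Si](C)(C)C(C)(C)C)cc(CC=O)c1O[Si](C)(C)C(C)(C)C | intermediate
27 | {2-TBSO-5-[(2R,3S)-5-bromo-3-(TBSO-methyl)-7-methoxy-2,3-dihydrobenzofuran-2-yl]-3-methoxyphenyl}acetic acid | COc1cc([C@@H]2Oc3c(OC)cc(Br)cc3[C@H]2CO[Si](C)(C)C(C)(C)C)cc(CC(=O)O)c1O[Si](C)(C)C(C)(C)C | intermediate
28 | (E)-2-[3-(tert-butyldimethylsilyloxy)prop-1-en-1-yl]-4,4,5,5-tetramethyl-1,3,2-dioxaborolane | CC(C)(C)[Si](C)(C)OC/C=C/B1OC(C)(C)C(C)(C)O1 | starting material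
29 | Ar*-acetic acid | COc1cc([C@@H]2Oc3c(OC)cc(/C=C/CO[Si](C)(C)C(C)(C)C)cc3[C@H]2CO[Si](C)(C)C(C)(C)C)cc(CC(=O)O)c1O[Si](C)(C)C(C)(C)C | intermediate
30 | mixed anhydride of 29 with pivalic acid (not isolated) | COc1cc([C@@H]2Oc3c(OC)cc(/C=C/CO[Si](C)(C)C(C)(C)C)cc3[C@H]2CO[Si](C)(C)C(C)(C)C)cc(CC(=O)OC(=O)C(C)(C)C)c1O[Si](C)(C)C(C)(C)C | intermediate
31 | (R)-4-benzyl-3-(Ar*-acetyl)oxazolidin-2-one (ring B arylacetyl imide) | COc1cc([C@@H]2Oc3c(OC)cc(/C=C/CO[Si](C)(C)C(C)(C)C)cc3[C@H]2CO[Si](C)(C)C(C)(C)C)cc(CC(=O)N2C(=O)OC[C@H]2Cc2ccccc2)c1O[Si](C)(C)C(C)(C)C | intermediate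
32 | (Z)-O-dibutylboryl enolate of 31 (not isolated) | CCCCB(CCCC)O/C(=C\c1cc([C@@H]2Oc3c(OC)cc(/C=C/CO[Si](C)(C)C(C)(C)C)cc3[C@H]2CO[Si](C)(C)C(C)(C)C)cc(OC)c1O[Si](C)(C)C(C)(C)C)N1C(=O)OC[C@H]1Cc1ccccc1 | intermediate
33 | (R)-4-benzyl-3-[(2R,3R)-2-Ar*-3-hydroxy-3-(4-TBSO-3-methoxyphenyl)propanoyl]oxazolidin-2-one | O=C([C@H](c1cc([C@@H]2Oc3c(OC)cc(/C=C/CO[Si](C)(C)C(C)(C)C)cc3[C@H]2CO[Si](C)(C)C(C)(C)C)cc(OC)c1O[Si](C)(C)C(C)(C)C)[C@@H](O)c1ccc(O[Si](C)(C)C(C)(C)C)c(OC)c1)N1C(=O)OC[C@H]1Cc1ccccc1 | intermediate
34 | (1R,2S)-2-Ar*-1-(4-TBSO-3-methoxyphenyl)propane-1,3-diol | OC[C@H](c1cc([C@@H]2Oc3c(OC)cc(/C=C/CO[Si](C)(C)C(C)(C)C)cc3[C@H]2CO[Si](C)(C)C(C)(C)C)cc(OC)c1O[Si](C)(C)C(C)(C)C)[C@@H](O)c1ccc(O[Si](C)(C)C(C)(C)C)c(OC)c1 | intermediate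
35 | (1R,2S)-2-Ar*-1-(4-TBSO-3-methoxyphenyl)propane-1,3-diyl diacetate (ring-opened unit 1, key-step precursor) | CC(=O)OC[C@H](c1cc([C@@H]2Oc3c(OC)cc(/C=C/CO[Si](C)(C)C(C)(C)C)cc3[C@H]2CO[Si](C)(C)C(C)(C)C)cc(OC)c1O[Si](C)(C)C(C)(C)C)[C@@H](OC(C)=O)c1ccc(O[Si](C)(C)C(C)(C)C)c(OC)c1 | intermediate
36 | ring A para-quinone methide: 3-(3-methoxy-4-oxocyclohexa-2,5-dien-1-ylidene)-2-aryl-propyl acetate with free ring B phenol, the two alkyl TBS ethers still in place, stereocentre as in 35 (not isolated) | CC(=O)OC[C@H](c1cc([C@@H]2Oc3c(OC)cc(/C=C/CO[Si](C)(C)C(C)(C)C)cc3[C@H]2CO[Si](C)(C)C(C)(C)C)cc(OC)c1O)C=C1C=CC(=O)C(OC)=C1 | intermediate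
37 | target monoacetate: {(2R,3S)-2-(4-hydroxy-3-methoxyphenyl)-5-[(2R,3S)-3-(hydroxymethyl)-5-[(E)-3-hydroxyprop-1-enyl]-7-methoxy-2,3-dihydrobenzofuran-2-yl]-7-methoxy-2,3-dihydrobenzofuran-3-yl}methyl acetate (not isolated) | COc1cc([C@@H]2Oc3c(OC)cc([C@@H]4Oc5c(OC)cc(/C=C/CO)cc5[C@H]4CO)cc3[C@H]2COC(C)=O)ccc1O | intermediate
38 | CNP0250921.1: (E)-3-{(2R,3S)-2-[(2R,3S)-2-(4-hydroxy-3-methoxyphenyl)-3-(hydroxymethyl)-7-methoxy-2,3-dihydrobenzofuran-5-yl]-3-(hydroxymethyl)-7-methoxy-2,3-dihydrobenzofuran-5-yl}prop-2-en-1-ol | COc1cc([C@@H]2Oc3c(OC)cc([C@@H]4Oc5c(OC)cc(/C=C/CO)cc5[C@H]4CO)cc3[C@H]2CO)ccc1O | target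

## Step count

Total: 21 steps. Longest linear sequence: 17 steps (steps 1–5, then 10–21); steps 6–8 and step 9 are side branches.

## Steps most likely to fail, with fallbacks

Step 21 (key step). The two aryl silyl ethers may not be cleaved at the same rate. If the ring A phenoxide forms and ejects acetate while the more hindered ring B oxygen is still silylated, the waiting quinone methide can be consumed by loss of the C3 proton (tautomerisation to a stilbene) or by adventitious water before the ring oxygen is available. The fallback separates nucleophile and trigger by orthogonal protection and sets out from imide 31. The Evans aldol is run with commercial vanillin acetate (4-formyl-2-methoxyphenyl acetate) under the conditions of step 18 to give the ring A acetate aldol adduct F1. LiBH4 reduces the imide and cleaves the aryl acetate to the phenolic triol F2, and Ac2O/pyridine/DMAP gives the triacetate F3. TBAF buffered with AcOH (THF, rt) removes the three silyl groups without touching the acetates and gives the ring B phenol F4, in which no quinone methide can form because ring A is still acetylated. K2CO3 in MeOH then cleaves the ring A acetate, so the methide arises next to an already free ring B phenoxide, which closes the ring; methanolysis of the remaining acetates in the same flask comes back to the route at target 38.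

Step 15. Ozone may attack the two electron-rich arenes, hypochlorous acid may chlorinate them during the chlorite stage, and the arylacetaldehyde may self-condense while it waits. The fallback avoids ozone and sets out from 25. Dihydroxylation of the terminal alkene with catalytic K2OsO4·2H2O and N-methylmorpholine N-oxide (acetone/H2O) gives the terminal 1,2-diol F5 as a mixture of carbinol epimers. NaIO4 (THF/H2O) cleaves the glycol to aldehyde 26, which is taken at once into a chlorite oxidation buffered with NaH2PO4 in the presence of 2-methyl-2-butene and comes back to the route at acid 27.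

Step 13. The ring closure may be incomplete or unselective: reversible acetyl migration onto a phenoxide can hold up the elimination, or a cis ring may form that does not equilibrate at the low temperature. The fallback uses a cationic closure, possible at this stage because no acid-sensitive group is present yet, and sets out from diol 20. TBAF in THF gives the bis-phenol diol F6. A sulfonic acid resin (Amberlyst 15, CH2Cl2, rt) then ionises the para-hydroxybenzylic alcohol, and capture of the cation by the ring C phenol under thermodynamic control should give the trans ring and come back to the route at 24.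

## Further compounds

F1 | step 21 | (R)-4-benzyl-3-[(2R,3R)-2-Ar*-3-(4-acetoxy-3-methoxyphenyl)-3-hydroxypropanoyl]oxazolidin-2-one | O=C([C@H](c1cc([C@@H]2Oc3c(OC)cc(/C=C/CO[Si](C)(C)C(C)(C)C)cc3[C@H]2CO[Si](C)(C)C(C)(C)C)cc(OC)c1O[Si](C)(C)C(C)(C)C)[C@@H](O)c1ccc(OC(C)=O)c(OC)c1)N1C(=O)OC[C@H]1Cc1ccccc1
F2 | step 21 | (1R,2S)-2-Ar*-1-(4-hydroxy-3-methoxyphenyl)propane-1,3-diol | OC[C@H](c1cc([C@@H]2Oc3c(OC)cc(/C=C/CO[Si](C)(C)C(C)(C)C)cc3[C@H]2CO[Si](C)(C)C(C)(C)C)cc(OC)c1O[Si](C)(C)C(C)(C)C)[C@@H](O)c1ccc(O)c(OC)c1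
F3 | step 21 | (1R,2S)-1-(4-acetoxy-3-methoxyphenyl)-2-Ar*-propane-1,3-diyl diacetate | CC(=O)OC[C@H](c1cc([C@@H]2Oc3c(OC)cc(/C=C/CO[Si](C)(C)C(C)(C)C)cc3[C@H]2CO[Si](C)(C)C(C)(C)C)cc(OC)c1O[Si](C)(C)C(C)(C)C)[C@@H](OC(C)=O)c1ccc(OC(C)=O)c(OC)c1
F4 | step 21 | desilylated triacetate: (1R,2S)-1-(4-acetoxy-3-methoxyphenyl)-2-{2-hydroxy-5-[(2R,3S)-3-(hydroxymethyl)-5-[(E)-3-hydroxyprop-1-enyl]-7-methoxy-2,3-dihydrobenzofuran-2-yl]-3-methoxyphenyl}propane-1,3-diyl diacetate | CC(=O)OC[C@H](c1cc([C@@H]2Oc3c(OC)cc(/C=C/CO)cc3[C@H]2CO)cc(OC)c1O)[C@@H](OC(C)=O)c1ccc(OC(C)=O)c(OC)c1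
F5 | step 15 | 3-{2-TBSO-5-[(2R,3S)-5-bromo-3-(TBSO-methyl)-7-methoxy-2,3-dihydrobenzofuran-2-yl]-3-methoxyphenyl}propane-1,2-diol (carbinol epimers) | COc1cc([C@@H]2Oc3c(OC)cc(Br)cc3[C@H]2CO[Si](C)(C)C(C)(C)C)cc(CC(O)CO)c1O[Si](C)(C)C(C)(C)C
F6 | step 13 | (1R,2S)-1-(3-allyl-4-hydroxy-5-methoxyphenyl)-2-(5-bromo-2-hydroxy-3-methoxyphenyl)propane-1,3-diol | OC[C@H](c1cc(Br)cc(OC)c1O)[C@@H](O)c1cc(OC)c(O)c(CC=C)c1
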